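## The problem

CNP0142137.1 (29) is a germacranolide whose ten-membered carbocycle (C1–C10) is bridged by an ether oxygen between C1 and C4. A 2,5-cis oxolane with a quaternary, methyl-bearing C4 therefore shares the ring with a γ-ylidene butenolide (O–C6, C7=C11, C12=O) whose enol double bond C5=C6 is cis within the ring. Four stereocentres lie on the bicycle (C1, C4, C8, C10) and a fifth in the (S)-2-methylglycidate on the C8 oxygen. C1 and C4 are tied together by any cycloaddition that makes the oxolane, and C1, being α-alkoxy, can direct a nucleophile to C10 by chelation. C8 is remote and can be controlled only while the skeleton is folded into something rigid, and nothing in the molecule fixes the absolute sense of C1/C4. The enol lactone, the allylic C13 acetate and the epoxy ester do not survive organometallic reagents, strong base or acid and must appear last. The tertiary C10 hydroxyl must be kept from transannular reactions in the medium ring. The feature that opens the problem is the oxidation pattern: C5=C6–O is a hydrated alkyne and C10 a methylated ketone. A bond from C5 to C10 then turns the ten-membered ring into a cyclohexanone (ring B, C5–C10) fused to a 7-oxanorbornane (C1–C5, C10, O), the α,β-epoxy ketone retron of an Eschenmoser–Tanabe fragmentation, with the oxolane recognisable as a furan Diels–Alder adduct.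

## Retrosynthesis

**C8 ester.** The C8–O acyl bond is cut first, giving diol 26 and (S)-2-methylglycidic acid 28, the oxidation product of (R)-2-methylglycidol 27. The epoxy ester would not survive any earlier step, and 26 already holds every ring atom. The forward acylation must take the secondary allylic hydroxyl and leave the tertiary C10 hydroxyl and the epoxide alone.

**Butenolide.** In 26 (silyl-protected as 25) the enol-lactone bond O–C6 and the C13–O acetate bond are cut together, leading back to hydroxy acid 23. This compound has the alkyne C5≡C6, the carboxyl C12 and a tertiary allylic alcohol at C7 next to an exo-methylene C11=C13. The neighbouring cut, an olefination that makes C7=C11 directly, would give a tetrasubstituted alkene whose geometry decides whether the lactone can close. In 23 C7 is still sp3, so the lactone ring itself puts C12 beside C6, and the acetate reaches C13 by allylic transposition instead of a separate oxidation. The forward reaction must hydrate the alkyne at C6 and not C5 (via oxo acid 24), dehydrate towards C5 with ring-cis geometry, and move the oxygen from C7 to C13.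

**C7–C11.** The C7–C11 bond of 23 is cut to ynone 19 and methyl 3-(dimethylamino)propanoate 20, an acrylate α-anion equivalent (aldol adduct 21, ammonium salt 22). This removes three carbons at once and uses the only position where C7 is electrophilic. The enolate must add 1,2 to the ynone.

**C7 oxygen and C10 methyl.** Ynone 19 comes from alkyne 18 by oxidation of C7, the only propargylic methylene. 18 comes from carbinol 17 by silylation, and 17 from ketone 16 by cutting the C10–CH3 bond. Adding the methyl group first removes the base-sensitive β-silyloxy ketone and uses the oxolane oxygen on C1 as the chelating group. The silyl ether on C10 is needed because a free hydroxyl would close a transannular hemiketal onto the C7 ketone.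

**Key cut.** Alkynone 16 is reconnected between C5 and C10 to epoxy ketone 14 (through tosylhydrazone 15). Compared with closing a ten-membered ring end to end, this forms the medium ring by cleaving the bond shared by two six-membered rings of a rigid tricycle. The precursor has only small rings and its ring-fusion stereocentres are of no consequence. The forward reaction must fragment faster than the epoxide is opened by solvent.

**C8 oxygen.** The C8–O bond of 14 is cut through alcohol 13 and boronate 12 to epoxy enone 11 (conjugate borylation, then oxidation). Only in the folded epoxide is one face of ring B exposed, so this is the point where C8 can be set relative to C1/C4. Both cycloaddition partners are achiral and a catalytic asymmetric version of that furan/alkyne addition cannot be relied on. The same step is therefore used to bring in absolute configuration by kinetic resolution.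

**Ring B oxidation level.** Enone 11 is traced to epoxy ketone 10 (dehydrogenation at C7–C8) and 10 to tricyclic enone 9 (epoxidation of C5=C10). The order is forced: a C7=C8 double bond beside the C5=C10 enone would be a phenol tautomer.

**Ring B.** Ring B of 9 is opened at C6–C7 (Dieckmann condensation of diester 7 via β-keto ester 8, then loss of the extra ester) and at C9–C10 (Negishi coupling of vinyl bromide 5 with zinc reagent 6). Letting the dienophile deliver the C6 carbonyl fixes where the methyl group sits; attaching ring B before the cycloaddition would leave that to chance.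

**Oxanorbornane.** Bromide 5 is the diimide reduction product of diene 4, the Diels–Alder adduct of 2-methylfuran 3 and ethyl 3-bromopropiolate 2 (from ethyl propiolate 1). Bonds C1–C10 and C4–C5 are cut. The cycloaddition sets C1–H and C4–CH3 cis without further effort and asks only for the regiochemistry that the orbital coefficients favour.

## Roads not taken

Alternative 1: The cut is the C4–O bond of the oxolane. Anodic oxidation of the ten-membered alkenylfuran diol A1 would make the C1 hydroxyl add across the ring to C4 of the furan radical cation, while solvent alcohol caps C12, giving lactol ether A2 with C5=C6 and C7=C11 already in place.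
- Merits: the butenolide carbons are carried as a furan from the start, the enol double bond appears directly with its geometry, and no alkyne hydration or acetate transposition is needed. In that respect this road is better than the chosen one.
- Weak points: A1 is itself a ten-membered ring with three stereocentres that has to be closed end to end. The quaternary C4 centre would be set by a transannular attack on a flexible ring. Over-oxidation and solvent capture at C4 compete. A further oxidation from lactol ether to lactone is needed.
- Comparison: the chosen plan has a longer endgame, but it obtains the medium ring and the cis oxolane from a rigid tricycle with no macrocyclisation.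

Alternative 2: The cut is C2–C3, with a temporary C5–C10 bond. A siloxy-Cope rearrangement of the divinylcyclohexanol silyl ether A3 would form C2–C3 and break C5–C10, giving cyclodecadiene lactone A4.
- Merits: like the chosen plan it unveils the ten-membered ring by cleaving a six-membered ring. It carries the complete lactone, including C13, through the ring expansion, which is more economical than annulating the butenolide afterwards.
- Weak points: it needs about 200 °C on a butenolide. A4 has no oxolane, C4=C5 instead of C5=C6, and a saturated C6. The C1–O–C4 bridge, the C10 carbinol and the enol double bond would all have to be made by oxidations on a flexible medium ring, where C1, C4 and C10 have no reliable control element.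
- Comparison: the chosen plan creates C1 and C4 in a cycloaddition and C10 under chelation, at the price of building the lactone late.

Alternative 3: The cut is C3–C4. Tin-hydride reduction of bromide A5 would generate the C3 radical, which closes 5-exo onto the β-alkoxycrotonate to give oxolane A6.
- Merits: such closures give 2,5-cis oxolanes dependably, and C1 and C10 can come from reagent-controlled asymmetric reactions. Absolute configuration is therefore secured without any resolution, which is better than the chosen plan, where half of the material is set aside in step 8.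
- Weak points: the quaternary acceptor carbon lowers rate and selectivity. A6 contains only C1–C6, C9 and C10. The ten-membered ring and the whole butenolide remain to be built, again by an end-to-end ring closure.
- Comparison: the chosen plan pays for its resolution with a ring synthesis that needs no macrocyclisation.

Key step: step 10

Assumption: 4-ethoxy-4-oxobutylzinc bromide (THF solution), methyl 3-(dimethylamino)propanoate, (R)-2-methylglycidol and Rh2(cap)4 are taken as catalogue chemicals.
Remark: compounds 4, 5 and 7–11 are racemates; names and SMILES show the enantiomer that step 8 carries forward. Atom numbers C1–C13 are those of the target.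

## Route

Step 1
Reactants: 1 ethyl propiolate
Product: 2 ethyl 3-bromopropiolate
Conditions: NBS, AgNO3 (10 mol%), acetone, rt
Reagents that add atoms: N-bromosuccinimide O=C1CCC(=O)N1Br
Why: Silver-catalysed electrophilic bromination of the terminal alkyne C–H (silver acetylide, then bromine transfer). The bromine makes C10 the electrophilic terminus of the dienophile and later the cross-coupling site.

Step 2
Reactants: 2 ethyl 3-bromopropiolate; 3 2-methylfuran
Product: 4 ethyl (1R,4S)-3-bromo-1-methyl-7-oxabicyclo[2.2.1]hepta-2,5-diene-2-carboxylate (racemic)
Conditions: neat 3 (5 equiv), 80 °C, sealed tube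
Reagents that add atoms: none
Why: Thermal Diels–Alder addition of a furan to a halopropiolate. The larger HOMO coefficient at the unsubstituted furan α-carbon pairs with the bromine-bearing β-carbon, so the methyl-bearing carbon (C4) should bond to the ester-bearing C5 and the C6 carbonyl ends up beside the quaternary centre. The cycloaddition fixes C1–H and C4–CH3 cis on the future oxolane.

Step 3
Reactants: 4 bromo diene ester
Product: 5 ethyl (1R,4S)-3-bromo-1-methyl-7-oxabicyclo[2.2.1]hept-2-ene-2-carboxylate (racemic)
Conditions: KO2CN=NCO2K, AcOH, MeOH, 0 °C → rt
Reagents that add atoms: none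
Why: Diimide reduces the strained disubstituted C2=C3 alkene far faster than the tetrasubstituted bromo-enoate alkene and does not touch the C–Br bond, which catalytic hydrogenation might cleave.

Step 4
Reactants: 5 vinyl bromide; 6 4-ethoxy-4-oxobutylzinc bromide
Product: 7 ethyl (1R,4S)-3-(4-ethoxy-4-oxobutyl)-1-methyl-7-oxabicyclo[2.2.1]hept-2-ene-2-carboxylate (racemic)
Conditions: Pd(dppf)Cl2 (5 mol%), THF, 50 °C
Reagents that add atoms: none
Why: Negishi coupling of a β-bromo enoate, an activated vinyl halide, with an ester-bearing alkylzinc halide forms C9–C10. The bidentate ferrocenylphosphine suppresses β-hydride elimination.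

Step 5
Reactants: 7 diester
Product: 9 tricyclic enone (1S,4R)-4-methyl-1,4-epoxy-1,2,3,4,7,8-hexahydronaphthalen-5(6H)-one (racemic; C6 ketone and C5=C10), via β-keto ester 8 (not isolated)
Conditions: KOtBu, THF, 0 °C → rt; AcOH; then LiCl, H2O, DMSO, 120 °C
Reagents that add atoms: none
Why: Dieckmann condensation: the enolate of the chain ester (C7) acylates the ring ester carbonyl C6 and closes ring B, driven by deprotonation of 8. Krapcho-type dealkoxycarbonylation in wet DMSO then removes the extra ester. Holding the temperature near 120 °C keeps the oxanorbornene below the range where it loses ethylene by cycloreversion.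

Step 6
Reactants: 9 tricyclic enone
Product: 10 exo-5,10-epoxy ketone (1S,4R,5R,10S; epoxide oxygen on the face of the oxygen bridge; racemic)
Conditions: H2O2 (30%), NaOH, MeOH, 0 °C
Reagents that add atoms: hydrogen peroxide OO
Why: Weitz–Scheffer nucleophilic epoxidation of the tetrasubstituted enone. Hydroperoxide adds to C10 from the exo face, as reagents generally do on 7-oxanorbornenes. The configuration at C5 and C10 has no later consequence.

Step 7
Reactants: 10 epoxy ketone
Product: 11 epoxy enone (C6 ketone and C7=C8; 1S,4R,5R,10S; racemic)
Conditions: IBX, DMSO/fluorobenzene, 70 °C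
Reagents that add atoms: none
Why: IBX dehydrogenation of a ketone to the enone through its enol. C7 is the only enolisable position because C5 is a quaternary epoxide carbon. With C5=C10 already epoxidised, the new double bond cannot tautomerise to a phenol.

Step 8
Reactants: 11 epoxy enone (racemic)
Product: 13 (1S,4R,5R,8S,10S)-8-hydroxy epoxy ketone (hydroxyl syn to the epoxide oxygen; single enantiomer), via pinacol boronate 12 (not isolated)
Conditions: B2pin2 (0.55 equiv), CuCl (5 mol%), (R,S)-Josiphos (6 mol%), NaOtBu (8 mol%), MeOH (2 equiv), THF, −20 °C to about half conversion; then H2O2, pH 7 buffer, 0 °C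
Reagents that add atoms: hydrogen peroxide OO
Why: Copper-catalysed enantioselective β-borylation of a cyclic enone, run as a kinetic resolution in the way known for asymmetric conjugate additions to 5-substituted cyclohexenones. The folded tricycle exposes only the convex face of ring B, the face of the epoxide oxygen, so boron enters C8 syn to the epoxide; the ligand enantiomer is chosen so that the catalyst accepts this face only in the (1S,4R) enone. Oxidation of the C–B bond with retention should give the 8S alcohol, and the slow (1R,4S) enone is removed by chromatography.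

Step 9
Reactants: 13 hydroxy epoxy ketone
Product: 14 (1S,4R,5R,8S,10S)-8-(tert-butyldimethylsilyloxy) epoxy ketone
Conditions: TBSCl, imidazole, DMF, rt
Reagents that add atoms: tert-butyldimethylsilyl chloride CC(C)(C)[Si](C)(C)Cl
Why: Silylation of the secondary alcohol under conditions that are neither strongly basic nor Lewis acidic, which avoids β-elimination of the β-hydroxy ketone and opening of the epoxide. The TBS ether is meant to last through step 16.

Step 10
Reactants: 14 silyloxy epoxy ketone
Product: 16 (1S,4R,8R)-8-(tert-butyldimethylsilyloxy)-4-methyl-1,4-epoxycyclodec-5-yn-10-one, via tosylhydrazone 15 (not isolated)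
Conditions: TsNHNH2 (1.1 equiv), AcOH/CH2Cl2 (1:1), −20 °C → rt
Reagents that add atoms: none
Why: Tosylhydrazide condenses with the only ketone (C6) to give hydrazone 15. Acid then opens the adjacent epoxide at C5, giving the 1-tosylazo-alkene with the oxygen left on C10. From this intermediate the C10 oxygen pushes, the C5–C10 bond breaks, p-toluenesulfinate and dinitrogen leave, and the C5≡C6 alkyne and the C10 ketone appear together. This is the Eschenmoser–Tanabe fragmentation, best known for turning 9,10-epoxy-1-decalones into cyclodec-5-ynones. The ten-membered ring is not closed end to end but unveiled by cleaving the bond shared by the two six-membered rings, so no ring-closure entropy is paid, and the oxolane remains as the C1–O–C4 bridge. No stereocentre is formed: C5 and C10 lose theirs, while C1, C4 and C8 are untouched. The step needs fragmentation to outrun solvolytic opening of the epoxide and β-elimination of the C8 silyloxy group. The rigid cis-fused tricycle holds the C5–C10 bond in the plane of the azo-alkene, loss of nitrogen and of the oxanorbornane strain makes the cleavage irreversible near room temperature, and no other carbonyl competes for the hydrazide.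

Step 11
Reactants: 16 alkynone
Product: 17 (1S,4R,8R,10R)-8-(tert-butyldimethylsilyloxy)-4,10-dimethyl-1,4-epoxycyclodec-5-yn-10-ol
Conditions: MeMgBr, CH2Cl2/Et2O, −78 °C; H2O
Reagents that add atoms: methylmagnesium bromide C[Mg]Br
Why: Grignard addition to an α-alkoxy ketone under Cram-chelate control. Magnesium bridges the C10 carbonyl and the oxolane oxygen on C1, and methyl enters from the side of C1–H, anti to C2, which should give the 10R carbinol. The low temperature keeps the β-silyloxy ketone from eliminating.

Step 12
Reactants: 17 tertiary alcohol
Product: 18 10-O-triethylsilyl ether of 17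
Conditions: TESOTf, 2,6-lutidine, CH2Cl2, −78 → 0 °C
Reagents that add atoms: triethylsilyl trifluoromethanesulfonate CC[Si](CC)(CC)OS(=O)(=O)C(F)(F)F
Why: Silyl triflate silylation of a hindered tertiary alcohol. The TES ether prevents transannular hemiketal formation with the C7 ketone of 19 and alkoxide-triggered side reactions in step 14.

Step 13
Reactants: 18 bis-silyl alkyne
Product: 19 (1S,4R,8S,10R)-8-(tert-butyldimethylsilyloxy)-4,10-dimethyl-10-(triethylsilyloxy)-1,4-epoxycyclodec-5-yn-7-one
Conditions: Rh2(cap)4 (1 mol%), t-BuOOH (70% aq.), 1,2-dichloroethane, 40 °C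
Reagents that add atoms: tert-butyl hydroperoxide CC(C)(C)OO
Why: Dirhodium caprolactamate/TBHP propargylic C–H oxidation: a tert-butylperoxyl radical abstracts the propargylic hydrogen and the mixed peroxide collapses to the ketone. C7 is the only propargylic methylene, since the other alkyne terminus is the quaternary C4.

Step 14
Reactants: 19 ynone; 20 methyl 3-(dimethylamino)propanoate
Product: 21 aldol adduct: methyl 3-(dimethylamino)-2-(7-hydroxy-C7-yl)propanoate of the bis-silyl macrocycle (mixture at C7 and C11)
Conditions: LiN(iPr)2, 20, THF, −78 °C; then 19; H2O
Reagents that add atoms: none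
Why: Aldol addition of a lithium ester enolate to the ynone carbonyl, the usual 1,2 course for hard lithium enolates at low temperature. 20 acts as an acrylate α-anion equivalent whose β-amino group does not eliminate from the enolate. The new centres at C7 and C11 are both destroyed later, so the diastereomer mixture is carried on.

Step 15
Reactants: 21 amino ester
Product: 23 2-(7-hydroxy-C7-yl)acrylic acid of the bis-silyl macrocycle (C11=C13 exo-methylene, C12 acid; mixture at C7), via ammonium iodide 22 (not isolated)
Conditions: MeI, MeOH, rt; then LiOH, THF/H2O, 0 °C → rt; HCl to pH 4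
Reagents that add atoms: lithium hydroxide [Li+].[OH-]
Why: Quaternisation of the amine followed by base-induced β-elimination (Hofmann-type, E1cB) unmasks the α-methylene ester, and the same hydroxide saponifies the methyl ester. The result is a Morita–Baylis–Hillman-type hydroxy acid that cannot be made from a ketone directly.

Step 16
Reactants: 23 hydroxy acid
Product: 25 (1S,4R,5E,8S,10R)-13-acetoxy-8-(tert-butyldimethylsilyloxy)-10-(triethylsilyloxy)-1,4-epoxygermacra-5,7(11)-dien-6,12-olide, via oxo acid 24 (not isolated)
Conditions: NaAuCl4·2H2O (5 mol%), MeCN/H2O (10:1), rt; evaporate; then Ac2O, NaOAc, 80 °C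
Reagents that add atoms: acetic anhydride CC(=O)OC(C)=O; sodium acetate [Na+].CC(=O)[O-]
Why: Gold-catalysed hydration of the alkyne with participation of the carboxyl group (5-exo attack on C6) puts the oxygen on C6 and gives 24 as its lactol. Hot acetic anhydride/acetate acetylates the lactol and eliminates acetic acid towards C5 (enol-lactonisation), and turns the tertiary allylic C7 acetate into the conjugated C7=C11 butenolide by SN2′ addition–elimination of acetate at C13. The lactone ring holds C12 cis to C6, and the dehydration should give the ring-cis (5E) alkene because the other isomer would place a trans double bond in the nine-membered oxacycle.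

Step 17
Reactants: 25 bis-silyl lactone
Product: 26 (1S,4R,5E,8S,10R)-13-acetoxy-8,10-dihydroxy-1,4-epoxygermacra-5,7(11)-dien-6,12-olide
Conditions: HF·pyridine, pyridine/THF, 0 °C → rt
Reagents that add atoms: none
Why: Fluoride cleavage of both silyl ethers in a buffered, weakly acidic medium that leaves the enol lactone and the allylic acetate intact.

Step 18
Reactants: 27 (R)-2-methylglycidol
Product: 28 (S)-2-methylglycidic acid
Conditions: RuCl3·xH2O (2 mol%), NaIO4, MeCN/EtOAc/H2O, 0 °C
Reagents that add atoms: sodium periodate [Na+].[O-]I(=O)(=O)=O; water O
Why: Ruthenium tetroxide oxidation (catalytic RuCl3, periodate as terminal oxidant) of a primary alcohol to the acid. The epoxide is inert and the stereocentre is untouched; only its descriptor changes from R to S.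

Step 19
Reactants: 26 diol; 28 (S)-2-methylglycidic acid
Product: 29 CNP0142137.1
Conditions: 2,4,6-trichlorobenzoyl chloride, Et3N, THF, 0 °C; then 26, DMAP, toluene, rt
Reagents that add atoms: none
Why: Yamaguchi esterification through the mixed 2,4,6-trichlorobenzoic anhydride. DMAP delivers the acyl group to the secondary allylic C8 hydroxyl, the tertiary C10 hydroxyl is too hindered to react, and the mild conditions spare the glycidate epoxide.

## Compound list

1 | ethyl propiolate | C#CC(=O)OCC | starting material
2 | ethyl 3-bromopropiolate | BrC#CC(=O)OCC | intermediate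
3 | 2-methylfuran | Cc1ccco1 | starting material
4 | ethyl (1R,4S)-3-bromo-1-methyl-7-oxabicyclo[2.2.1]hepta-2,5-diene-2-carboxylate (racemic) | CCOC(=O)C1=C(Br)[C@@H]2C=C[C@@]1(C)O2 | intermediate
5 | ethyl (1R,4S)-3-bromo-1-methyl-7-oxabicyclo[2.2.1]hept-2-ene-2-carboxylate (racemic) | CCOC(=O)C1=C(Br)[C@@H]2CC[C@@]1(C)O2 | intermediate
6 | 4-ethoxy-4-oxobutylzinc bromide | CCOC(=O)CCC[Zn]Br | starting material
7 | ethyl (1R,4S)-3-(4-ethoxy-4-oxobutyl)-1-methyl-7-oxabicyclo[2.2.1]hept-2-ene-2-carboxylate (racemic) | CCOC(=O)CCCC1=C(C(=O)OCC)[C@@]2(C)CC[C@@H]1O2 | intermediate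
8 | tricyclic β-keto ester, 7-ethoxycarbonyl derivative of 9 (racemic, C7 epimers and enol) | O=C1C(C(=O)OCC)CCC2=C1[C@@]3(C)CC[C@@H]2O3 | intermediate (not isolated)
9 | tricyclic enone, (1S,4R)-4-methyl-1,4-epoxy-1,2,3,4,7,8-hexahydronaphthalen-5(6H)-one (racemic) | O=C1CCCC2=C1[C@@]3(C)CC[C@@H]2O3 | intermediate
10 | exo-5,10-epoxide of 9, (1S,4R,5R,10S), epoxide oxygen syn to the oxygen bridge (racemic) | O=C1CCC[C@]2(O3)[C@@H]4CC[C@@](C)(O4)[C@]231 | intermediate
11 | epoxy enone, 7,8-didehydro derivative of 10 (racemic) | O=C1C=CC[C@]2(O3)[C@@H]4CC[C@@](C)(O4)[C@]231 | intermediate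
12 | 8-(pinacolboryl) epoxy ketone, boron syn to the epoxide oxygen | O=C1C[C@@H](B5OC(C)(C)C(C)(C)O5)C[C@]2(O3)[C@@H]4CC[C@@](C)(O4)[C@]231 | intermediate (not isolated)
13 | (1S,4R,5R,8S,10S)-8-hydroxy epoxy ketone | O=C1C[C@@H](O)C[C@]2(O3)[C@@H]4CC[C@@](C)(O4)[C@]231 | intermediate
14 | (1S,4R,5R,8S,10S)-8-(tert-butyldimethylsilyloxy) epoxy ketone | O=C1C[C@@H](O[Si](C)(C)C(C)(C)C)C[C@]2(O3)[C@@H]4CC[C@@](C)(O4)[C@]231 | intermediate
15 | C6 tosylhydrazone of 14 | Cc1ccc(cc1)S(=O)(=O)NN=C1C[C@@H](O[Si](C)(C)C(C)(C)C)C[C@]2(O3)[C@@H]4CC[C@@](C)(O4)[C@]231 | intermediate (not isolated)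
16 | (1S,4R,8R)-8-(tert-butyldimethylsilyloxy)-4-methyl-1,4-epoxycyclodec-5-yn-10-one | O=C1C[C@H](O[Si](C)(C)C(C)(C)C)CC#C[C@@]2(C)CC[C@@H]1O2 | intermediate
17 | (1S,4R,8R,10R)-8-(tert-butyldimethylsilyloxy)-4,10-dimethyl-1,4-epoxycyclodec-5-yn-10-ol | C[C@@]1(O)C[C@H](O[Si](C)(C)C(C)(C)C)CC#C[C@@]2(C)CC[C@@H]1O2 | intermediate
18 | 10-O-triethylsilyl ether of 17 | C[C@@]1(O[Si](CC)(CC)CC)C[C@H](O[Si](C)(C)C(C)(C)C)CC#C[C@@]2(C)CC[C@@H]1O2 | intermediate
19 | (1S,4R,8S,10R)-7-oxo derivative of 18 (ynone) | C[C@@]1(O[Si](CC)(CC)CC)C[C@H](O[Si](C)(C)C(C)(C)C)C(=O)C#C[C@@]2(C)CC[C@@H]1O2 | intermediate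
20 | methyl 3-(dimethylamino)propanoate | COC(=O)CCN(C)C | starting material
21 | aldol adduct, C7 tertiary alcohol bearing CH(CH2NMe2)CO2Me (mixture at C7 and C11) | C[C@@]1(O[Si](CC)(CC)CC)C[C@H](O[Si](C)(C)C(C)(C)C)C(O)(C(CN(C)C)C(=O)OC)C#C[C@@]2(C)CC[C@@H]1O2 | intermediate
22 | trimethylammonium iodide of 21 | C[C@@]1(O[Si](CC)(CC)CC)C[C@H](O[Si](C)(C)C(C)(C)C)C(O)(C(C[N+](C)(C)C)C(=O)OC)C#C[C@@]2(C)CC[C@@H]1O2.[I-] | intermediate (not isolated)
23 | α-methylene β-hydroxy acid, C7 tertiary alcohol bearing C(=CH2)CO2H (mixture at C7) | C[C@@]1(O[Si](CC)(CC)CC)C[C@H](O[Si](C)(C)C(C)(C)C)C(O)(C(=C)C(=O)O)C#C[C@@]2(C)CC[C@@H]1O2 | intermediate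
24 | 6-oxo acid from hydration of 23 at C6 (in equilibrium with its lactol) | C[C@@]1(O[Si](CC)(CC)CC)C[C@H](O[Si](C)(C)C(C)(C)C)C(O)(C(=C)C(=O)O)C(=O)C[C@@]2(C)CC[C@@H]1O2 | intermediate (not isolated)
25 | (1S,4R,5E,8S,10R)-13-acetoxy-8-(tert-butyldimethylsilyloxy)-10-(triethylsilyloxy)-1,4-epoxygermacra-5,7(11)-dien-6,12-olide | CC(=O)OCC1=C2/C(=C\[C@@]3(C)CC[C@H](O3)[C@](C)(O[Si](CC)(CC)CC)C[C@@H]2O[Si](C)(C)C(C)(C)C)OC1=O | intermediate
26 | (1S,4R,5E,8S,10R)-13-acetoxy-8,10-dihydroxy-1,4-epoxygermacra-5,7(11)-dien-6,12-olide | CC(=O)OCC1=C2/C(=C\[C@@]3(C)CC[C@H](O3)[C@](C)(O)C[C@@H]2O)OC1=O | intermediate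
27 | (R)-2-methylglycidol | OC[C@]1(C)CO1 | starting material
28 | (S)-2-methylglycidic acid | OC(=O)[C@]1(C)CO1 | intermediate
29 | CNP0142137.1, the 8-O-[(S)-2-methylglycidate] of 26 | CC(=O)OCC1=C2/C(=C\[C@@]3(C)CC[C@H](O3)[C@](C)(O)C[C@@H]2OC(=O)[C@]2(C)CO2)OC1=O | target

## Step count and least certain steps

Total: 19 steps. Longest linear sequence: 18 steps (steps 1–17 and 19, from 1 to 29); step 18 is a one-step side branch.

**Step 10 (key step).** Condensation at C6, which is flanked by the quaternary epoxide carbon, may be slow. Acid-promoted opening of the epoxide, loss of the silyl group or β-elimination of the C8 silyloxy group could then overtake hydrazone formation. Addition of sulfinate or acetic acid to the strained alkyne after the cleavage is a second risk. Fallback: starting from 14, condensation with 1-amino-2-phenylaziridine (as its acetate, CH2Cl2, 0 °C) gives the N-(2-phenylaziridin-1-yl)imine F1. On gentle warming under neutral conditions F1 fragments with loss of styrene and nitrogen, with no acid and no sulfinate present, and rejoins the route at 16.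

**Step 16.** The tertiary propargylic alcohol may undergo Meyer–Schuster rearrangement before the carboxyl group adds. The tertiary acetate may eliminate towards C8 instead of shifting to C13. The dehydration may stop at the wrong C5=C6 geometry. Fallback: from 23, AgNO3 (10 mol%) in acetone closes the lactone directly by 5-exo-dig addition of the acid to the alkyne without water, giving the 7-hydroxy-11(13)-methylene ylidene lactone F2. Acetylation of F2 with Ac2O/DMAP/Et3N at room temperature then triggers the allylic acetate shift under nucleophilic catalysis, and a trace of iodine equilibrates the enol double bond if the kinetic isomer is obtained. The sequence rejoins the route at 25.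

**Step 8.** The resolution may discriminate poorly between the enantiomers, so that the alcohol is formed with low enantiomeric purity. The alkoxide base may also isomerise the epoxy enone by vinylogous opening of the epoxide. Fallback: from racemic 11, the same borylation/oxidation with an achiral ligand (xantphos) is taken to full conversion to give racemic 13. Esterification with (R)-O-methylmandelic acid (DCC, DMAP) gives the diastereomeric esters F3 (1S,4R series) and F4 (1R,4S series), which are separated by chromatography or crystallisation. Mild methanolysis of F3 (K2CO3, MeOH, −10 °C) returns enantiopure 13.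

**Step 13.** Hydrogen abstraction may occur at other activated C–H bonds (C1–H beside the ether oxygen, C8–H). C7 is deactivated by the neighbouring silyloxy group, and the aqueous peroxide may cause partial desilylation. Fallback: from 18, SeO2 (cat.)/t-BuOOH in CH2Cl2 hydroxylates C7 by an ene/[2,3]-sigmatropic sequence without free radicals, giving propargylic alcohol F5 (either epimer). Dess–Martin periodinane then oxidises F5 to 19.

**Step 11.** The conformation of the medium ring, rather than chelation, may decide the face of attack and give the C10 epimer; enolisation with β-elimination of the silyloxy group is a lesser risk. Fallback: from 16, Wittig methylenation (Ph3P=CH2) gives the 10-methylene compound F6. Epoxidation of this 1,1-disubstituted alkene (mCPBA, NaHCO3) delivers oxygen, not carbon, to the more open face and gives spiro-epoxide F7. LiEt3BH opens F7 at its CH2 group to 17, so the outcome at C10 is the reverse of a sterically controlled Grignard addition.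

Further compounds
F1 | step 10 | N-(2-phenylaziridin-1-yl)imine of 14 at C6 (mixture at the aziridine carbon) | c1ccccc1C1CN1N=C1C[C@@H](O[Si](C)(C)C(C)(C)C)C[C@]2(O3)[C@@H]4CC[C@@](C)(O4)[C@]231
F2 | step 16 | 7-hydroxy-11(13)-methylene 5-ylidene lactone, bis-silyl ether (mixture at C7, C5=C6 geometry open) | C=C1C(=O)OC2=C[C@@]3(C)CC[C@H](O3)[C@](C)(O[Si](CC)(CC)CC)C[C@H](O[Si](C)(C)C(C)(C)C)C12O
F3 | step 8 | (R)-O-methylmandelate of 13 | O=C1C[C@@H](OC(=O)[C@H](OC)c2ccccc2)C[C@]2(O3)[C@@H]4CC[C@@](C)(O4)[C@]231
F4 | step 8 | (R)-O-methylmandelate of the enantiomer of 13 | O=C1C[C@H](OC(=O)[C@H](OC)c2ccccc2)C[C@@]2(O3)[C@H]4CC[C@](C)(O4)[C@@]231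
F5 | step 13 | 7-hydroxy derivative of 18 (propargylic alcohol, mixture at C7) | C[C@@]1(O[Si](CC)(CC)CC)C[C@H](O[Si](C)(C)C(C)(C)C)C(O)C#C[C@@]2(C)CC[C@@H]1O2
F6 | step 11 | 10-methylene analogue of 16 | C=C1C[C@H](O[Si](C)(C)C(C)(C)C)CC#C[C@@]2(C)CC[C@@H]1O2
F7 | step 11 | C10 spiro-epoxide of F6 with the oxygen in the position of the C10 hydroxyl of 17 | C1O[C@@]12C[C@H](O[Si](C)(C)C(C)(C)C)CC#C[C@@]3(C)CC[C@@H]2O3
A1 | alternative 1 | ten-membered 2-alkenylfuran 1,10-diol, C8 O-triethylsilyl (C4=C5 geometry open) | CC(=O)OCc1coc2c1[C@@H](O[Si](CC)(CC)CC)C[C@@](C)(O)[C@@H](O)CCC(C)=C2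
A2 | alternative 1 | 12-methoxy lactol ether of the core (both C12 epimers), C8 O-triethylsilyl | CC(=O)OCC1=C2/C(=C\[C@@]3(C)CC[C@H](O3)[C@](C)(O)C[C@@H]2O[Si](CC)(CC)CC)OC1OC
A3 | alternative 2 | butenolide-fused trans-1-vinyl-2-isopropenylcyclohexanol trimethylsilyl ether | C=C[C@@]1(O[Si](C)(C)C)C[C@H](O[Si](CC)(CC)CC)C2=C(CO[Si](C)(C)C(C)(C)C)C(=O)O[C@H]2[C@@H]1C(C)=C
A4 | alternative 2 | cyclodeca-1(10),4-diene 6,12-olide with C10 silyl enol ether | C[Si](C)(C)O/C1=C\CC/C(C)=C/[C@@H]2OC(=O)C(CO[Si](C)(C)C(C)(C)C)=C2[C@@H](O[Si](CC)(CC)CC)C1
A5 | alternative 3 | C3 bromide carrying the (E)-β-alkoxycrotonate on the C1 oxygen | CCOC(=O)/C=C(\C)O[C@@H](CCBr)[C@](C)(O[Si](CC)(CC)CC)CO[Si](C)(C)C(C)(C)C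
A6 | alternative 3 | 2,5-cis oxolane with C4 methyl and CH2CO2Et arm | CCOC(=O)C[C@@]1(C)CC[C@H](O1)[C@](C)(O[Si](CC)(CC)CC)CO[Si](C)(C)C(C)(C)C
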